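The rate constants are made up; the result is computed.

- Per molar per second is the unit of the catalysed step, so it can stand against the side step, which runs per second, only once I multiply it by the concentration of free catalyst; that product is a pseudo-first-order constant.

substrate 1.0 M; free catalyst 0.063 mol%; time 30 min

1. how much target there is at 30 min, in percent of the substrate charged
2. how much side product there is at 30 min, in percent of the substrate charged

    free catalyst → spent catalyst (k1 = 0.00276 s⁻¹)
    crystals ⇌ target, rate k2*(cs2 - [target]) while solid is left; crystals form when [target] > cs2 (cs2 = 0.77 M, k2 = 3.38 s⁻¹)
    substrate → intermediate (k3 = 0.0489 s⁻¹)
    free catalyst + intermediate → free catalyst + target (k4 = 15.9 M⁻¹ s⁻¹)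
    intermediate → side product (k5 = 0.0197 s⁻¹)

- In this flask substrate turns into intermediate, and intermediate goes either with free catalyst to target or by itself to side product, while free catalyst decays to spent catalyst.
- At the charge the catalysed step has 0.0100 s⁻¹ against 0.0197 s⁻¹ for the side step. Both are first order in intermediate, so its concentration cancels.
- I carry one quantity: the branching ratio, catalysed constant over side constant, here 0.508. Intermediate reaches target in the share ratio over one plus ratio.
- In the first extreme free catalyst stays whole, which gives 33.7% target. In the second it dies at once, and no intermediate becomes target.
- This flask lies near the first extreme: free catalyst lasts 6.04 min on average, while a molecule waits 0.341 min as substrate and 0.561 min as intermediate, a passage of 0.902 min.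
- After that passage I reckon that 86.1% of the free catalyst stands, so the ratio drifts to 0.438. I commit to 30.5% target and 69.5% side product, since 30 min is longer than the passage.
- That target, 0.305 M, is less than the solubility of 0.77 M, so I expect no crystals.
- The forecast, whose averaging “gives an alternating series”, puts target at 30.4% and side product at 69.6%, its target close to mine.
- The flask gives 30.4% target and 69.6% side product.

- At 0.236 min the side step uses intermediate 2.0 times as fast as the catalysed step. The branching ratio, decayed to that moment, gives 2.05 for the same comparison.
- For the neighbour flask with 0.16 mol% of free catalyst, the ratio starts at 1.29, the passage is 0.710 min, and the ratio drifts to 1.15, which means 53.5% target. That neighbour flask gives 53.3% target and 46.7% side product.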